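**Plan** (lignan numbering: guaiacyl half C7–C9, syringyl half C7'–C9', glycerol side chain C7''–C9'')
1. Retrosynthesis, last to first: the side chain is cut at C7''–C8'' (Evans glycolate aldol) and at the aryl-O–CH2 bond of its precursor (phenol O-alkylation); the O–C9' ring bond is cut (lactone reduction, mesylate closure); then C8–C9 and C8'–C7' are cut together by a carbonyl ylide (3+2) cycloaddition.
2. Enabling feature: in the tetrahydrofuran ring that carries the syringyl group, C9H2–O–C7'H(aryl) is a C–O–C triad whose two ends carry the bonds to be made, i.e. the carbonyl ylide of a syringaldehyde ether; the ring-fusion bond C8–C8' is then the C=C of a 5-aryl butenolide (ring C7–O–C9'–C8'–C8).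
3. Forward: the lactone ring with C7 is made first, the cycloaddition adds the second ring to give an endo,exo-furofuranone, the C9' carbonyl is taken to CH2 with re-closure of the ring, and the side chain is joined last.
4. Stereochemistry: C7 from a zinc–ProPhenol alkynylation; C8, C8' and C7' from the cycloaddition (anti to the C7 aryl group, cis fusion, endo aryl); C7'' and C8'' from (S)-4-benzyloxazolidin-2-one.

Key step: step 5

Remark: the sense of induction of the zinc–ProPhenol alkynylation is taken as (R,R)-ligand → (S)-carbinol and is to be checked on 3 by Mosher ester analysis; the antipodal ligand is used if the sense is opposite.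

**Route**

Step 1
Reactants: 1 4-(benzyloxy)-3-methoxybenzaldehyde; 2 methyl propiolate
Product: 3 methyl (S)-4-[4-(benzyloxy)-3-methoxyphenyl]-4-hydroxybut-2-ynoate
Conditions: (R,R)-ProPhenol (10 mol%), Me2Zn (3 equiv), Ph3PO (20 mol%), toluene, 0–4 °C; aq. NH4Cl
Reagents that add atoms: none
Why: Zinc–ProPhenol-catalysed asymmetric alkynylation, in which the dinuclear zinc complex holds the aldehyde and the zinc acetylide of 2 and delivers the alkynyl group to one carbonyl face, should set the (S)-carbinol that becomes C7.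

Step 2
Reactants: 3 methyl (S)-4-[4-(benzyloxy)-3-methoxyphenyl]-4-hydroxybut-2-ynoate
Product: 5 (R)-5-[4-(benzyloxy)-3-methoxyphenyl]furan-2(5H)-one, via Z-hydroxy enoate 4 (not isolated)
Conditions: H2 (1 atm), Pd/CaCO3 poisoned with Pb(OAc)2 (Lindlar catalyst), quinoline, EtOAc, rt; then SiO2, CH2Cl2, rt
Reagents that add atoms: none
Why: Lindlar semihydrogenation adds H2 syn to give the Z-enoate, whose hydroxyl then lies next to the ester and lactonises with loss of methanol, the carbinol centre being untouched (the descriptor changes from S to R only because the neighbouring carbon loses CIP priority).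

Step 3
Reactants: 6 syringaldehyde (4-hydroxy-3,5-dimethoxybenzaldehyde)
Product: 7 4-(allyloxy)-3,5-dimethoxybenzaldehyde
Conditions: allyl bromide, K2CO3, DMF, 50 °C
Reagents that add atoms: allyl bromide, C=CCBr
Why: Williamson ether synthesis on the phenoxide gives an allyl ether that should survive fluoride, hydride and sulfonylation and can later be removed by palladium catalysis without touching the benzyl ether.

Step 4
Reactants: 7 4-(allyloxy)-3,5-dimethoxybenzaldehyde
Product: 8 4-(allyloxy)-3,5-dimethoxybenzaldehyde bis[(trimethylsilyl)methyl] acetal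
Conditions: Me3SiCH2OH (2.5 equiv), PPTS (5 mol%), benzene, reflux, Dean–Stark; Et3N quench
Reagents that add atoms: (trimethylsilyl)methanol, C[Si](C)(C)CO
Why: Acid-catalysed acetalisation with azeotropic removal of water installs two silylmethoxy groups, one of which becomes the leaving group and the other the silicon trigger for ylide formation.

Step 5
Reactants: 8 4-(allyloxy)-3,5-dimethoxybenzaldehyde bis[(trimethylsilyl)methyl] acetal; 5 (R)-5-[4-(benzyloxy)-3-methoxyphenyl]furan-2(5H)-one
Product: 11 (3R,3aS,6S,6aR)-6-[4-(allyloxy)-3,5-dimethoxyphenyl]-3-[4-(benzyloxy)-3-methoxyphenyl]tetrahydro-1H,3H-furo[3,4-c]furan-1-one (syringyl endo; guaiacyl exo; cis ring fusion), via chloro ether 9 (not isolated), via carbonyl ylide 10 (not isolated)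
Conditions: 8 (1.7 equiv), AcCl (1.7 equiv), CH2Cl2, 0 °C → rt, volatiles removed; then 5 (1 equiv), CsF (4 equiv), MeCN, rt
Reagents that add atoms: none
Why: Acetyl chloride turns acetal 8 into α-chloro ether 9, fluoride attack on silicon then expels chloride in a 1,3-elimination to give the non-stabilised carbonyl ylide 10 (the C9–O–C7' triad), and 10 adds across the C8=C8' bond of butenolide 5; the closest known reaction type is the fluoride-induced 1,3-elimination of 1-chloroalkyl (trimethylsilyl)methyl ethers with (3+2) cycloaddition of the ylide to electron-poor alkenes. The tetrahydrofuran ring (C9, O, C7', C8', C8) is closed by a suprafacial (3+2) cycloaddition of the four-electron C–O–C dipole to the lactone C=C, or at the stepwise limit by Michael addition of the CH2 terminus followed by 5-endo attack of the lactone enolate on the oxocarbenium carbon, so that C8–C9 and C8'–C7' form in one operation. Regioselectivity follows from the polarisation of the dipole: the electron-rich aryl group stabilises positive charge at C7', the CH2 terminus is therefore the nucleophilic end and bonds to the β-carbon C8, and C7' bonds to the α-carbon C8'. C8 and C8' should come out cis because the addition is suprafacial on a Z-alkene held in a five-membered ring, and their sense relative to C7 is controlled by approach of the dipole to the lactone face opposite the C7 aryl group. C7' is controlled by an endo transition state of the W-shaped (E) ylide in which the aryl group lies over the lactone carbonyl, which places the syringyl group cis to C9' (endo on the bicycle). The step needs face, regio and endo selectivity and no loss of configuration at the acidic C7–H of 5; the first two are secured by the C7 substituent and the polarised dipole, whereas the endo preference and the mildness of suspended CsF towards 5 are the points at risk.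

Step 6
Reactants: 11 the furofuranone of step 5
Product: 12 {(2S,3S,4S)-2-[4-(allyloxy)-3,5-dimethoxyphenyl]-4-[(R)-[4-(benzyloxy)-3-methoxyphenyl](hydroxy)methyl]tetrahydrofuran-3-yl}methanol
Conditions: LiBH4, THF, 0 °C → rt
Reagents that add atoms: none
Why: Hydride reduction of the lactone carbonyl with ring opening should give the 1,4-diol and leave the ethers, the terminal alkene and all four stereocentres untouched.

Step 7
Reactants: 12 the diol of step 6
Product: 14 (1R,3aS,4S,6aS)-4-[4-(allyloxy)-3,5-dimethoxyphenyl]-1-[4-(benzyloxy)-3-methoxyphenyl]tetrahydro-1H,3H-furo[3,4-c]furan, via primary mesylate 13 (not isolated)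
Conditions: MsCl (1.1 equiv), pyridine, CH2Cl2, 0 °C → rt
Reagents that add atoms: none
Why: The primary alcohol is sulfonylated faster than the hindered benzylic one and the benzylic hydroxyl then displaces the mesylate in a 5-exo-tet Williamson closure, so the benzylic C–O bond is never broken and C7 keeps its configuration.

Step 8
Reactants: 14 the allyl-protected furofuran of step 7
Product: 15 4-[(1S,3aS,4R,6aS)-4-[4-(benzyloxy)-3-methoxyphenyl]tetrahydro-1H,3H-furo[3,4-c]furan-1-yl]-2,6-dimethoxyphenol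
Conditions: Pd(PPh3)4 (5 mol%), morpholine, THF, rt
Reagents that add atoms: none
Why: Tsuji–Trost-type deallylation, in which zerovalent palladium ionises the aryl allyl ether to a π-allyl complex that morpholine captures, should free the phenol under neutral conditions that leave the benzyl ether and the acid-labile endo benzylic ether alone.

Step 9
Reactants: 16 (S)-4-benzyloxazolidin-2-one
Product: 17 (S)-4-benzyl-3-(bromoacetyl)oxazolidin-2-one
Conditions: n-BuLi, THF, −78 °C; then bromoacetyl bromide, −78 → 0 °C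
Reagents that add atoms: bromoacetyl bromide, BrCC(Br)=O
Why: N-Acylation of the lithiated carbamate occurs at the acyl bromide, which is far more electrophilic than the alkyl bromide, and gives the auxiliary-bearing alkylating agent.

Step 10
Reactants: 15 the phenol of step 8; 17 (S)-4-benzyl-3-(bromoacetyl)oxazolidin-2-one
Product: 18 (S)-4-benzyl-3-[(aryloxy)acetyl]oxazolidin-2-one in which the aryloxy group is the phenoxy group of 15
Conditions: K2CO3, acetone, rt
Reagents that add atoms: none
Why: Williamson alkylation of the hindered 2,6-dimethoxyphenoxide at the activated α-bromo carbonyl carbon (SN2) should attach the glycolyl imide without touching any stereocentre.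

Step 11
Reactants: 18 the aryloxyacetyl imide of step 10; 19 4-(benzyloxy)-3,5-dimethoxybenzaldehyde
Product: 21 (S)-4-benzyl-3-[(2S,3R)-2-(aryloxy)-3-[4-(benzyloxy)-3,5-dimethoxyphenyl]-3-hydroxypropanoyl]oxazolidin-2-one (aryloxy as in 18), via boron enolate 20 (not isolated)
Conditions: Bu2BOTf (1.2 equiv), i-Pr2NEt (1.4 equiv), CH2Cl2, −78 → 0 °C; then 19, −78 → 0 °C; pH 7 buffer, MeOH, 30% H2O2, 0 °C
Reagents that add atoms: none
Why: Evans syn-aldol reaction of the Z-boron enolate through a closed chair (Zimmerman–Traxler) transition state, with the aldehyde approaching the enolate face away from the benzyl group of the auxiliary, should set C8'' and C7'' as the (2S,3R)-syn adduct that corresponds to the threo (7''R,8''R) side chain.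

Step 12
Reactants: 21 the aldol adduct of step 11
Product: 22 (1R,2R)-1-[4-(benzyloxy)-3,5-dimethoxyphenyl]-2-(aryloxy)propane-1,3-diol (aryloxy as in 18)
Conditions: LiBH4, THF, MeOH (1.5 equiv), 0 °C
Reagents that add atoms: none
Why: Hydride attacks the exocyclic imide carbonyl and reductive cleavage should give the primary alcohol (C9'') and release the oxazolidinone without epimerising the adjacent aryloxy-bearing carbon.

Step 13
Reactants: 22 the dibenzyl ether of step 12
Product: 23 (1R,2R)-1-(4-hydroxy-3,5-dimethoxyphenyl)-2-{4-[(1S,3aS,4R,6aS)-4-(4-hydroxy-3-methoxyphenyl)tetrahydro-1H,3H-furo[3,4-c]furan-1-yl]-2,6-dimethoxyphenoxy}propane-1,3-diol (target)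
Conditions: H2 (1 atm), 10% Pd/C, EtOAc, rt, stopped at full conversion
Reagents that add atoms: none
Why: Hydrogenolysis of the two aryl benzyl ethers on palladium is much faster under neutral conditions than cleavage of the dialkyl benzylic ethers or the benzylic alcohol, so both phenols should be freed with the six stereocentres kept.

**Compound list**

1 | 4-(benzyloxy)-3-methoxybenzaldehyde | COc1cc(C=O)ccc1OCc1ccccc1 | starting material
2 | methyl propiolate | C#CC(=O)OC | starting material
3 | methyl (S)-4-[4-(benzyloxy)-3-methoxyphenyl]-4-hydroxybut-2-ynoate | COC(=O)C#C[C@@H](O)c1ccc(OCc2ccccc2)c(OC)c1 | intermediate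
4 | methyl (R,Z)-4-[4-(benzyloxy)-3-methoxyphenyl]-4-hydroxybut-2-enoate | COC(=O)/C=C\[C@@H](O)c1ccc(OCc2ccccc2)c(OC)c1 | intermediate (not isolated)
5 | (R)-5-[4-(benzyloxy)-3-methoxyphenyl]furan-2(5H)-one | COc1cc([C@@H]2OC(=O)C=C2)ccc1OCc1ccccc1 | intermediate
6 | syringaldehyde | COc1cc(C=O)cc(OC)c1O | starting material
7 | 4-(allyloxy)-3,5-dimethoxybenzaldehyde | COc1cc(C=O)cc(OC)c1OCC=C | intermediate
8 | 4-(allyloxy)-3,5-dimethoxybenzaldehyde bis[(trimethylsilyl)methyl] acetal | COc1cc(C(OC[Si](C)(C)C)OC[Si](C)(C)C)cc(OC)c1OCC=C | intermediate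
9 | [4-(allyloxy)-3,5-dimethoxyphenyl](chloro)methyl (trimethylsilyl)methyl ether | COc1cc(C(Cl)OC[Si](C)(C)C)cc(OC)c1OCC=C | intermediate (not isolated)
10 | (E)-carbonyl ylide of 7 and methylene, [4-(allyloxy)-3,5-dimethoxybenzylidene]oxonium methylide | [CH2-]/[O+]=C/c1cc(OC)c(OCC=C)c(OC)c1 | intermediate (not isolated)
11 | (3R,3aS,6S,6aR)-6-[4-(allyloxy)-3,5-dimethoxyphenyl]-3-[4-(benzyloxy)-3-methoxyphenyl]tetrahydro-1H,3H-furo[3,4-c]furan-1-one | COc1cc([C@@H]2OC(=O)[C@@H]3[C@H]2CO[C@@H]3c2cc(OC)c(OCC=C)c(OC)c2)ccc1OCc1ccccc1 | intermediate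
12 | {(2S,3S,4S)-2-[4-(allyloxy)-3,5-dimethoxyphenyl]-4-[(R)-[4-(benzyloxy)-3-methoxyphenyl](hydroxy)methyl]tetrahydrofuran-3-yl}methanol | COc1cc([C@H](O)[C@@H]2CO[C@H](c3cc(OC)c(OCC=C)c(OC)c3)[C@@H]2CO)ccc1OCc1ccccc1 | intermediate
13 | primary methanesulfonate of 12 | COc1cc([C@H](O)[C@@H]2CO[C@H](c3cc(OC)c(OCC=C)c(OC)c3)[C@@H]2COS(C)(=O)=O)ccc1OCc1ccccc1 | intermediate (not isolated)
14 | (1R,3aS,4S,6aS)-4-[4-(allyloxy)-3,5-dimethoxyphenyl]-1-[4-(benzyloxy)-3-methoxyphenyl]tetrahydro-1H,3H-furo[3,4-c]furan | COc1cc([C@@H]2OC[C@@H]3[C@H]2CO[C@@H]3c2cc(OC)c(OCC=C)c(OC)c2)ccc1OCc1ccccc1 | intermediate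
15 | 4-[(1S,3aS,4R,6aS)-4-[4-(benzyloxy)-3-methoxyphenyl]tetrahydro-1H,3H-furo[3,4-c]furan-1-yl]-2,6-dimethoxyphenol | COc1cc([C@@H]2OC[C@@H]3[C@H]2CO[C@@H]3c2cc(OC)c(O)c(OC)c2)ccc1OCc1ccccc1 | intermediate
16 | (S)-4-benzyloxazolidin-2-one | O=C1N[C@@H](Cc2ccccc2)CO1 | starting material
17 | (S)-4-benzyl-3-(bromoacetyl)oxazolidin-2-one | O=C(CBr)N1[C@@H](Cc2ccccc2)COC1=O | intermediate
18 | (S)-4-benzyl-3-[(aryloxy)acetyl]oxazolidin-2-one, aryloxy = phenoxy group of 15 | COc1cc([C@@H]2OC[C@@H]3[C@H]2CO[C@@H]3c2cc(OC)c(OCC(=O)N4[C@@H](Cc5ccccc5)COC4=O)c(OC)c2)ccc1OCc1ccccc1 | intermediate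
19 | 4-(benzyloxy)-3,5-dimethoxybenzaldehyde | COc1cc(C=O)cc(OC)c1OCc1ccccc1 | starting material
20 | Z-configured dibutylboron enolate of 18 | COc1cc([C@@H]2OC[C@@H]3[C@H]2CO[C@@H]3c2cc(OC)c(O/C=C(\OB(CCCC)CCCC)N4[C@@H](Cc5ccccc5)COC4=O)c(OC)c2)ccc1OCc1ccccc1 | intermediate (not isolated)
21 | (2S,3R)-syn aldol adduct of 18 and 19 | COc1cc([C@@H]2OC[C@@H]3[C@H]2CO[C@@H]3c2cc(OC)c(O[C@H](C(=O)N4[C@@H](Cc5ccccc5)COC4=O)[C@H](O)c4cc(OC)c(OCc5ccccc5)c(OC)c4)c(OC)c2)ccc1OCc1ccccc1 | intermediate
22 | (1R,2R)-1-[4-(benzyloxy)-3,5-dimethoxyphenyl]-2-(aryloxy)propane-1,3-diol, aryloxy = phenoxy group of 15 | COc1cc([C@@H]2OC[C@@H]3[C@H]2CO[C@@H]3c2cc(OC)c(O[C@H](CO)[C@H](O)c4cc(OC)c(OCc5ccccc5)c(OC)c4)c(OC)c2)ccc1OCc1ccccc1 | intermediate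
23 | (1R,2R)-1-(4-hydroxy-3,5-dimethoxyphenyl)-2-{4-[(1S,3aS,4R,6aS)-4-(4-hydroxy-3-methoxyphenyl)tetrahydro-1H,3H-furo[3,4-c]furan-1-yl]-2,6-dimethoxyphenoxy}propane-1,3-diol | COc1cc([C@@H]2OC[C@@H]3[C@H]2CO[C@@H]3c2cc(OC)c(O[C@H](CO)[C@H](O)c3cc(OC)c(O)c(OC)c3)c(OC)c2)ccc1O | target

**Summary**

Total step count: 13. Longest linear sequence: 10 steps (steps 1, 2, 5, 6, 7, 8, 10, 11, 12, 13).

Steps most likely to fail:

Step 5. What may go wrong: poor endo or regio control in the cycloaddition, collapse of ylide 10 to the aryl oxirane before it is trapped, or fluoride-induced racemisation of butenolide 5 through its 2-oxidofuran form. Fallback (sets out from 7 and 5, comes back at 11): the two bonds are made one after the other. Aldehyde 7 is reduced (NaBH4, MeOH) to [4-(allyloxy)-3,5-dimethoxyphenyl]methanol F1, which is alkylated (NaH, Bu3SnCH2I, THF–DMF) to tributyl({[4-(allyloxy)-3,5-dimethoxybenzyl]oxy}methyl)stannane F2. Tin–lithium exchange (n-BuLi, −78 °C), conversion into the cuprate (CuBr·SMe2, TMSCl) and conjugate addition to 5 anti to the aryl group should give the trans lactone (4S,5R)-4-({[4-(allyloxy)-3,5-dimethoxybenzyl]oxy}methyl)-5-[4-(benzyloxy)-3-methoxyphenyl]dihydrofuran-2(3H)-one F3. Detrifluoroacetylative diazo transfer (LiHMDS, CF3CO2CH2CF3, −78 °C, to the 3-(trifluoroacetyl) lactone F4; then MsN3, Et3N, MeCN) gives the 3-diazo lactone F5. Rh2(OAc)4-catalysed 1,5 C–H insertion of the carbenoid into the benzylic ether C–H then forms C8'–C7' with the aryl group endo and returns the route at 11.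

Step 11. What may go wrong: ionisation and epimerisation of the endo benzylic ether (C7') by the Lewis acidic Bu2BOTf, or sluggish enolisation and eroded facial control caused by the very bulky aryloxy group. Fallback (sets out from 19 and 15, comes back at 22): aldehyde 19 is homologated with ethyl diazoacetate (SnCl2 cat., Roskamp reaction) to ethyl 3-[4-(benzyloxy)-3,5-dimethoxyphenyl]-3-oxopropanoate F6 and brominated (NBS) to ethyl 2-bromo-3-[4-(benzyloxy)-3,5-dimethoxyphenyl]-3-oxopropanoate F7. Phenol 15 displaces the bromide (K2CO3, acetone) to give the α-aryloxy β-keto ester F8 as a pair of labile epimers. Asymmetric transfer hydrogenation with dynamic kinetic resolution (RuCl(p-cymene)[(S,S)-TsDPEN], HCO2H–Et3N) should give the syn ethyl (2S,3R)-2-(aryloxy)-3-hydroxy ester F9, and LiBH4 reduction of the ester returns the route at 22.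

Step 1. What may go wrong: insufficient or reversed asymmetric induction and slow addition to the electron-rich aldehyde. Fallback (sets out from 1, comes back at 5): vinylmagnesium bromide addition to 1 gives racemic 1-[4-(benzyloxy)-3-methoxyphenyl]prop-2-en-1-ol F10. Lipase-catalysed acylation (Novozym 435, vinyl acetate) should convert the (R)-enantiomer into (R)-1-[4-(benzyloxy)-3-methoxyphenyl]allyl acetate F11 while the (S)-alcohol is separated. Methanolysis (K2CO3, MeOH) gives (R)-1-[4-(benzyloxy)-3-methoxyphenyl]prop-2-en-1-ol F12, and acryloyl chloride with Et3N gives (R)-1-[4-(benzyloxy)-3-methoxyphenyl]allyl acrylate F13. Ring-closing metathesis with the second-generation Grubbs catalyst (CH2Cl2, 40 °C) gives 5 and bypasses steps 1 and 2.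

**Further compounds**

F1 | step 5 | [4-(allyloxy)-3,5-dimethoxyphenyl]methanol | COc1cc(CO)cc(OC)c1OCC=C
F2 | step 5 | tributyl({[4-(allyloxy)-3,5-dimethoxybenzyl]oxy}methyl)stannane | CCCC[Sn](CCCC)(CCCC)COCc1cc(OC)c(OCC=C)c(OC)c1
F3 | step 5 | (4S,5R)-4-({[4-(allyloxy)-3,5-dimethoxybenzyl]oxy}methyl)-5-[4-(benzyloxy)-3-methoxyphenyl]dihydrofuran-2(3H)-one | COc1cc([C@@H]2OC(=O)C[C@H]2COCc2cc(OC)c(OCC=C)c(OC)c2)ccc1OCc1ccccc1
F4 | step 5 | 3-(trifluoroacetyl) derivative of F3 | COc1cc([C@@H]2OC(=O)C(C(=O)C(F)(F)F)[C@H]2COCc2cc(OC)c(OCC=C)c(OC)c2)ccc1OCc1ccccc1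
F5 | step 5 | 3-diazo derivative of F3 | COc1cc([C@@H]2OC(=O)C(=[N+]=[N-])[C@H]2COCc2cc(OC)c(OCC=C)c(OC)c2)ccc1OCc1ccccc1
F6 | step 11 | ethyl 3-[4-(benzyloxy)-3,5-dimethoxyphenyl]-3-oxopropanoate | CCOC(=O)CC(=O)c1cc(OC)c(OCc2ccccc2)c(OC)c1
F7 | step 11 | ethyl 2-bromo-3-[4-(benzyloxy)-3,5-dimethoxyphenyl]-3-oxopropanoate | CCOC(=O)C(Br)C(=O)c1cc(OC)c(OCc2ccccc2)c(OC)c1
F8 | step 11 | ethyl 2-(aryloxy)-3-[4-(benzyloxy)-3,5-dimethoxyphenyl]-3-oxopropanoate, aryloxy = phenoxy group of 15 | COc1cc([C@@H]2OC[C@@H]3[C@H]2CO[C@@H]3c2cc(OC)c(OC(C(=O)OCC)C(=O)c4cc(OC)c(OCc5ccccc5)c(OC)c4)c(OC)c2)ccc1OCc1ccccc1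
F9 | step 11 | ethyl (2S,3R)-2-(aryloxy)-3-[4-(benzyloxy)-3,5-dimethoxyphenyl]-3-hydroxypropanoate, aryloxy = phenoxy group of 15 | COc1cc([C@@H]2OC[C@@H]3[C@H]2CO[C@@H]3c2cc(OC)c(O[C@H](C(=O)OCC)[C@H](O)c4cc(OC)c(OCc5ccccc5)c(OC)c4)c(OC)c2)ccc1OCc1ccccc1
F10 | step 1 | racemic 1-[4-(benzyloxy)-3-methoxyphenyl]prop-2-en-1-ol | C=CC(O)c1ccc(OCc2ccccc2)c(OC)c1
F11 | step 1 | (R)-1-[4-(benzyloxy)-3-methoxyphenyl]allyl acetate | C=C[C@@H](OC(C)=O)c1ccc(OCc2ccccc2)c(OC)c1
F12 | step 1 | (R)-1-[4-(benzyloxy)-3-methoxyphenyl]prop-2-en-1-ol | C=C[C@@H](O)c1ccc(OCc2ccccc2)c(OC)c1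
F13 | step 1 | (R)-1-[4-(benzyloxy)-3-methoxyphenyl]allyl acrylate | C=CC(=O)O[C@H](C=C)c1ccc(OCc2ccccc2)c(OC)c1
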